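**Retrosynthetic overview**
- The target quinone comes from its hydroquinone, a 2-(2,5-dihydroxyphenyl)furan, by a mild dehydrogenation.
- The plan rests on the furan O1–C2 bond, where C2 is the furan carbon bonded to the six-membered quinone ring. Opening that bond shows the hydroquinone-furan to be an isomer, at the same oxidation level, of a 2-allyl-1,4-benzoquinone whose side chain carries a formyl group cis to the benzylic CH2. The furan is the only ring made, and it is closed last.
- The allyl quinone comes from a 2,5-dimethoxyphenyl (Z)-alkenylstannane by tin-to-formyl exchange, O-acylation and oxidative demethylation. The stannane comes from hydroxyl-directed trans-hydrostannation of a benzyl-substituted propargylic alcohol.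
- That alcohol comes from 2,5-dimethoxybenzyl bromide and an (R)-configured terminal alkynol. The alkynol's single stereocentre is set by asymmetric transfer hydrogenation of a silyl ynone made from the Weinreb amide of 4-methylpent-3-enoic acid and ethynyltrimethylsilane.

Key step: step 10

Remark: the carbinol carbon keeps the descriptor R from the transfer hydrogenation to the target, because its unsaturated carbon neighbour (alkynyl, alkenyl or furyl) always ranks above the CH2 group.

**Step 1**
Reactants: 1 4-methylpent-3-enoic acid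
Product: 2 N-methoxy-N,4-dimethylpent-3-enamide
Conditions: 1,1'-carbonyldiimidazole, CH2Cl2, 0 °C to rt; then MeNHOMe·HCl, rt
Reagents that add atoms: N,O-dimethylhydroxylamine hydrochloride, CNOC.Cl
Why: Weinreb amide formation through the acyl imidazolide, a near-neutral activation that should leave the β,γ-alkene out of conjugation.

**Step 2**
Reactants: 2 N-methoxy-N,4-dimethylpent-3-enamide; 3 ethynyltrimethylsilane
Product: 5 6-methyl-1-(trimethylsilyl)hept-5-en-1-yn-3-one, via lithium (trimethylsilyl)acetylide 4 (not isolated)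
Conditions: 3, n-BuLi, THF, −78 °C; then 2, −78 to −20 °C; cold aq. NH4Cl
Reagents that add atoms: none
Why: Weinreb ketone synthesis with a lithium acetylide, in which N-methoxy chelation should stop the addition at the ketone stage and keep the skipped enone away from base until the cold quench.

**Step 3**
Reactants: 5 6-methyl-1-(trimethylsilyl)hept-5-en-1-yn-3-one
Product: 6 (3R)-6-methyl-1-(trimethylsilyl)hept-5-en-1-yn-3-ol
Conditions: Ru[(R,R)-TsNCH(Ph)CH(Ph)NH](p-cymene) (1 mol %), i-PrOH, rt
Reagents that add atoms: none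
Why: Noyori asymmetric transfer hydrogenation of an alkynyl ketone, in which the alkynyl group takes the place of the aryl group of an aryl ketone in the six-membered hydride-transfer transition state, so that the (R,R)-catalyst should give the (R)-alcohol, and the base-free amido complex spares the enolisable ynone.

**Step 4**
Reactants: 6 (3R)-6-methyl-1-(trimethylsilyl)hept-5-en-1-yn-3-ol
Product: 7 (3R)-6-methylhept-5-en-1-yn-3-ol
Conditions: K2CO3 (cat.), MeOH, 0 °C to rt
Reagents that add atoms: none
Why: Protodesilylation of the C(sp)–Si bond by carbonate-catalysed methanolysis, which does not touch the carbinol stereocentre.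

**Step 5**
Reactants: 7 (3R)-6-methylhept-5-en-1-yn-3-ol; 8 2,5-dimethoxybenzyl bromide
Product: 9 (4R)-1-(2,5-dimethoxyphenyl)-7-methyloct-6-en-2-yn-4-ol
Conditions: CuI (20 mol %), Cs2CO3, MeCN, rt
Reagents that add atoms: none
Why: Copper-mediated coupling of a terminal alkyne with a benzyl bromide through the copper acetylide, in which C-alkylation should outrun O-benzylation of the un-ionised secondary alcohol and the mild carbonate base limits propargyl-to-allenyl isomerisation.

**Step 6**
Reactants: 9 (4R)-1-(2,5-dimethoxyphenyl)-7-methyloct-6-en-2-yn-4-ol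
Product: 10 (2Z,4R)-1-(2,5-dimethoxyphenyl)-7-methyl-3-(tributylstannyl)octa-2,6-dien-4-ol
Conditions: Bu3SnH, [(C5Me5)RuCl]4 (2.5 mol %), CH2Cl2, rt
Reagents that add atoms: tributyltin hydride, CCCC[SnH](CCCC)CCCC
Why: Ruthenium-catalysed hydroxyl-directed trans-hydrostannation, in which a hydrogen bond from the carbinol OH to the Ru–Cl unit steers tin to the proximal alkyne carbon C3 and anti addition of H and Sn places tin cis to the benzylic CH2, while the arene and the trisubstituted alkene are inert.

**Step 7**
Reactants: 10 (2Z,4R)-1-(2,5-dimethoxyphenyl)-7-methyl-3-(tributylstannyl)octa-2,6-dien-4-ol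
Product: 12 (2Z)-4-(2,5-dimethoxyphenyl)-2-[(1R)-1-hydroxy-4-methylpent-3-enyl]but-2-enal, via dilithio alkenyl alkoxide 11 (not isolated)
Conditions: MeLi (3 equiv), THF, −78 to −40 °C; then DMF, −78 to 0 °C; aq. NH4Cl
Reagents that add atoms: N,N-dimethylformamide, CN(C)C=O
Why: Tin–lithium exchange with retention of alkene geometry followed by formylation with DMF (Bouveault-type aldehyde synthesis), in which the first equivalent of MeLi forms the alkoxide, the second gives the configurationally stable alkenyllithium 11, and the enal is released only on work-up.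

**Step 8**
Reactants: 12 (2Z)-4-(2,5-dimethoxyphenyl)-2-[(1R)-1-hydroxy-4-methylpent-3-enyl]but-2-enal; 13 isovaleryl chloride
Product: 14 (2Z,4R)-1-(2,5-dimethoxyphenyl)-3-formyl-7-methylocta-2,6-dien-4-yl 3-methylbutanoate
Conditions: pyridine, CH2Cl2, 0 °C
Reagents that add atoms: none
Why: O-Acylation of a secondary allylic alcohol with an acid chloride and pyridine, run without a nucleophilic amine catalyst so that the Morita–Baylis–Hillman-type enal is not attacked in an SN2' sense.

**Step 9**
Reactants: 14 (2Z,4R)-1-(2,5-dimethoxyphenyl)-3-formyl-7-methylocta-2,6-dien-4-yl 3-methylbutanoate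
Product: 15 2-[(2Z,4R)-3-formyl-7-methyl-4-(3-methylbutanoyloxy)octa-2,6-dienyl]-1,4-benzoquinone
Conditions: (NH4)2Ce(NO3)6 (2.5 equiv), MeCN/H2O (4:1), 0 °C, short reaction time; cold extractive work-up, used at once
Reagents that add atoms: water, O
Why: Oxidative demethylation of a 1,4-dimethoxybenzene to the 1,4-benzoquinone with tetravalent cerium (electron transfer, then attack of water at the two methoxy-bearing carbons), which is fast at 0 °C and should spare the enal, the ester and the trisubstituted alkene.

**Step 10**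
Reactants: 15 2-[(2Z,4R)-3-formyl-7-methyl-4-(3-methylbutanoyloxy)octa-2,6-dienyl]-1,4-benzoquinone
Product: 18 (1R)-1-[5-(2,5-dihydroxyphenyl)furan-3-yl]-4-methylpent-3-enyl 3-methylbutanoate, via o-quinone methide 16 (not isolated), via furanium phenolate 17 (not isolated)
Conditions: Et3N (0.1 equiv), CH2Cl2, 0 °C to rt, Ar, dark
Reagents that add atoms: none
Why: Proposed new method: Et3N should shuttle a proton from the side-chain CH2 (vinylogous to the C4 carbonyl of the quinone and γ to the enal) to that carbonyl oxygen, giving the 4-hydroxy o-quinone methide 16, whose formyl oxygen then adds to the methide carbon to form O1–C2 (furanium phenolate 17), and loss of the C2 proton aromatises the furan and the benzene ring at once, so that the quinone is reduced and the side chain oxidised without any external redox reagent. The closest known reaction types are the amine-induced tautomerisation of allyl- and prenylquinones to o-quinone methides that close to 2H-chromenes, and the cyclodehydration of cis γ-oxygenated enals to furans; capture of such a methide by a carbonyl oxygen to give a furan has no direct precedent. The furan is closed by a 5-exo-trig attack of oxygen on the exocyclic methide C=C (equally a 4π closure of a 1-oxapentadienyl cation), and no other ring is formed. No stereocentre is created, and the (R)-acyloxy carbon is a spectator because it lies outside the tautomerising π-system. The step needs O(formyl)–C(methide) closure to win over oxa-6π closure of the ring oxygen onto C3 of the chain (2H-chromene) and over 1,4-elimination of isovalerate from the extended enolate. The (2Z) alkene fixed in step 6 holds the formyl group next to the methide carbon, chromene formation is reversible whereas the double aromatisation is not, and a catalytic weak base at low temperature keeps the enolate concentration small.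

**Step 11**
Reactants: 18 (1R)-1-[5-(2,5-dihydroxyphenyl)furan-3-yl]-4-methylpent-3-enyl 3-methylbutanoate
Product: 19 (1R)-1-[5-(3,6-dioxocyclohexa-1,4-dien-1-yl)furan-3-yl]-4-methylpent-3-enyl 3-methylbutanoate
Conditions: Ag2O, MgSO4, Et2O, rt
Reagents that add atoms: none
Why: Dehydrogenation of a hydroquinone to the 1,4-benzoquinone with Ag2O, a neutral heterogeneous oxidant that should leave the furan, the ester and the alkene untouched.

**Compound list**
1 | 4-methylpent-3-enoic acid | CC(C)=CCC(=O)O | starting material
2 | N-methoxy-N,4-dimethylpent-3-enamide | CC(C)=CCC(=O)N(C)OC | intermediate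
3 | ethynyltrimethylsilane | C#C[Si](C)(C)C | starting material
4 | lithium (trimethylsilyl)acetylide | [Li]C#C[Si](C)(C)C | intermediate (not isolated)
5 | 6-methyl-1-(trimethylsilyl)hept-5-en-1-yn-3-one | CC(C)=CCC(=O)C#C[Si](C)(C)C | intermediate
6 | (3R)-6-methyl-1-(trimethylsilyl)hept-5-en-1-yn-3-ol | CC(C)=CC[C@@H](O)C#C[Si](C)(C)C | intermediate
7 | (3R)-6-methylhept-5-en-1-yn-3-ol | CC(C)=CC[C@@H](O)C#C | intermediate
8 | 2,5-dimethoxybenzyl bromide | COc1ccc(OC)c(CBr)c1 | starting material
9 | (4R)-1-(2,5-dimethoxyphenyl)-7-methyloct-6-en-2-yn-4-ol | CC(C)=CC[C@@H](O)C#CCc1cc(OC)ccc1OC | intermediate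
10 | (2Z,4R)-1-(2,5-dimethoxyphenyl)-7-methyl-3-(tributylstannyl)octa-2,6-dien-4-ol | CC(C)=CC[C@@H](O)/C(=C/Cc1cc(OC)ccc1OC)[Sn](CCCC)(CCCC)CCCC | intermediate
11 | dilithio alkenyl alkoxide, the (2E,4R)-3-lithio-4-lithiooxy analogue of 10 | CC(C)=CC[C@@H](O[Li])/C([Li])=C/Cc1cc(OC)ccc1OC | intermediate (not isolated)
12 | (2Z)-4-(2,5-dimethoxyphenyl)-2-[(1R)-1-hydroxy-4-methylpent-3-enyl]but-2-enal | CC(C)=CC[C@@H](O)/C(C=O)=C/Cc1cc(OC)ccc1OC | intermediate
13 | isovaleryl chloride (3-methylbutanoyl chloride) | CC(C)CC(=O)Cl | starting material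
14 | (2Z,4R)-1-(2,5-dimethoxyphenyl)-3-formyl-7-methylocta-2,6-dien-4-yl 3-methylbutanoate | CC(C)=CC[C@@H](OC(=O)CC(C)C)/C(C=O)=C/Cc1cc(OC)ccc1OC | intermediate
15 | 2-[(2Z,4R)-3-formyl-7-methyl-4-(3-methylbutanoyloxy)octa-2,6-dienyl]-1,4-benzoquinone | CC(C)=CC[C@@H](OC(=O)CC(C)C)/C(C=O)=C/CC1=CC(=O)C=CC1=O | intermediate
16 | 4-hydroxy o-quinone methide tautomer of 15 (exocyclic C=C at the former benzylic carbon, ring C=O ortho to it) | CC(C)=CC[C@@H](OC(=O)CC(C)C)/C(C=O)=C/C=C1C=C(O)C=CC1=O | intermediate (not isolated)
17 | 2-aryl-2H-furan-1-ium phenolate zwitterion formed by O1–C2 closure | CC(C)=CC[C@@H](OC(=O)CC(C)C)C1=CC(c2cc(O)ccc2[O-])[O+]=C1 | intermediate (not isolated)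
18 | (1R)-1-[5-(2,5-dihydroxyphenyl)furan-3-yl]-4-methylpent-3-enyl 3-methylbutanoate | CC(C)=CC[C@@H](OC(=O)CC(C)C)c1coc(-c2cc(O)ccc2O)c1 | intermediate
19 | (1R)-1-[5-(3,6-dioxocyclohexa-1,4-dien-1-yl)furan-3-yl]-4-methylpent-3-enyl 3-methylbutanoate | CC(C)=CC[C@@H](OC(=O)CC(C)C)c1coc(C2=CC(=O)C=CC2=O)c1 | target

**Step count**
Total: 11 steps. Longest linear sequence: 11 steps, from 1 to 19; compounds 3, 8 and 13 enter as bought partners.

**Steps most likely to fail**

Step 10 (proposed new method). Three processes may defeat it: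
- loss of isovalerate by base-induced 1,4-elimination through the extended enolate;
- closure at the ring oxygen to give a 2H-chromene in place of the furan;
- hydrogen exchange between the product hydroquinone and unreacted quinone, which would park the precursor in its unreactive reduced form.

The fallback builds the furan by the classical butenolide reduction and keeps the arene as its dimethyl ether. It sets out from alkynol 7 and comes back to the route at the target 19.
- Silylation of 7 (t-BuMe2SiCl, imidazole, DMF) should give tert-butyl(dimethyl){[(3R)-6-methylhept-5-en-1-yn-3-yl]oxy}silane F1.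
- Deprotonation (n-BuLi, THF, −78 °C) and addition to 2,5-dimethoxybenzaldehyde (COc1ccc(OC)c(C=O)c1) should give (4R)-4-[tert-butyl(dimethyl)silyl]oxy-1-(2,5-dimethoxyphenyl)-7-methyloct-6-en-2-yn-1-ol F2. It forms as a mixture of epimers at the benzylic carbinol, which is lost later.
- Hydroxyl-directed trans-hydroalumination with NaAlH2(OCH2CH2OMe)2 in THF and an iodine quench should give the (2Z)-3-iodo-alkenol F3, with iodine cis to the benzylic carbinol.
- Cyclocarbonylation (PdCl2(PPh3)2, CO 1 atm, K2CO3, THF) should give 5-(2,5-dimethoxyphenyl)-3-[(1R)-1-[tert-butyl(dimethyl)silyl]oxy-4-methylpent-3-enyl]furan-2(5H)-one F4.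
- Reduction with i-Bu2AlH at −78 °C and dehydration of the lactol on dilute acid work-up should give the 2-aryl-4-alkylfuran silyl ether F5.
- Bu4NF in THF should free (1R)-1-[5-(2,5-dimethoxyphenyl)furan-3-yl]-4-methylpent-3-en-1-ol F6.
- Acylation with 13 and pyridine should give (1R)-1-[5-(2,5-dimethoxyphenyl)furan-3-yl]-4-methylpent-3-enyl 3-methylbutanoate F7.
- Oxidative demethylation with (NH4)2Ce(NO3)6 in MeCN/H2O at 0 °C should give 19.

Step 7. The tin–lithium exchange may be incomplete at the hindered trisubstituted alkenylstannane, MeLi may instead deprotonate the benzylic, allylic CH2, and the alkenyllithium may lose its geometry on warming. The fallback avoids organolithium chemistry. It sets out from stannane 10 and comes back at enal ester 14.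
- Acylation of 10 with 13 and pyridine should give (2Z,4R)-1-(2,5-dimethoxyphenyl)-7-methyl-3-(tributylstannyl)octa-2,6-dien-4-yl 3-methylbutanoate F8.
- Iododestannation (I2, CH2Cl2, 0 °C, retention) should give (2Z,4R)-1-(2,5-dimethoxyphenyl)-3-iodo-7-methylocta-2,6-dien-4-yl 3-methylbutanoate F9. With the hydroxyl already acylated, iodoetherification onto the trisubstituted alkene is excluded.
- Palladium-catalysed reductive carbonylation (Pd(PPh3)4, CO, slow addition of Bu3SnH, THF, 50 °C) should convert the C–I bond into the formyl group with retention and give 14.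

Step 5. The base may isomerise the skipped aryl alkyne to the aryl allene, the free carbinol may be O-benzylated, and the benzyl bromide may homocouple. The fallback forms the benzyl–alkyne bond first, on a silyl-capped acetylide, and sets the stereocentre afterwards. It sets out from benzyl bromide 8 and comes back at alkynol 9.
- The Grignard reagent of 3 (EtMgBr, THF) with 8 and catalytic CuBr at reflux should give [3-(2,5-dimethoxyphenyl)prop-1-yn-1-yl]trimethylsilane F10.
- Buffered desilylation (Bu4NF, AcOH, THF, 0 °C) should give 1,4-dimethoxy-2-(prop-2-yn-1-yl)benzene F11.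
- Lithiation (n-BuLi, THF, −78 °C) and acylation with Weinreb amide 2 should give 1-(2,5-dimethoxyphenyl)-7-methyloct-6-en-2-yn-4-one F12.
- Transfer hydrogenation of F12 with the catalyst of step 3 should give 9.

**Further compounds**
F1 | step 10 | tert-butyl(dimethyl){[(3R)-6-methylhept-5-en-1-yn-3-yl]oxy}silane | CC(C)=CC[C@@H](O[Si](C)(C)C(C)(C)C)C#C
F2 | step 10 | (4R)-4-[tert-butyl(dimethyl)silyl]oxy-1-(2,5-dimethoxyphenyl)-7-methyloct-6-en-2-yn-1-ol (C1 epimers) | CC(C)=CC[C@@H](O[Si](C)(C)C(C)(C)C)C#CC(O)c1cc(OC)ccc1OC
F3 | step 10 | (2Z,4R)-4-[tert-butyl(dimethyl)silyl]oxy-1-(2,5-dimethoxyphenyl)-3-iodo-7-methylocta-2,6-dien-1-ol (C1 epimers) | CC(C)=CC[C@@H](O[Si](C)(C)C(C)(C)C)/C(I)=C/C(O)c1cc(OC)ccc1OC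
F4 | step 10 | 5-(2,5-dimethoxyphenyl)-3-[(1R)-1-[tert-butyl(dimethyl)silyl]oxy-4-methylpent-3-enyl]furan-2(5H)-one (C5 epimers) | CC(C)=CC[C@@H](O[Si](C)(C)C(C)(C)C)C1=CC(c2cc(OC)ccc2OC)OC1=O
F5 | step 10 | tert-butyl{[(1R)-1-[5-(2,5-dimethoxyphenyl)furan-3-yl]-4-methylpent-3-enyl]oxy}dimethylsilane | CC(C)=CC[C@@H](O[Si](C)(C)C(C)(C)C)c1coc(-c2cc(OC)ccc2OC)c1
F6 | step 10 | (1R)-1-[5-(2,5-dimethoxyphenyl)furan-3-yl]-4-methylpent-3-en-1-ol | CC(C)=CC[C@@H](O)c1coc(-c2cc(OC)ccc2OC)c1
F7 | step 10 | (1R)-1-[5-(2,5-dimethoxyphenyl)furan-3-yl]-4-methylpent-3-enyl 3-methylbutanoate | CC(C)=CC[C@@H](OC(=O)CC(C)C)c1coc(-c2cc(OC)ccc2OC)c1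
F8 | step 7 | (2Z,4R)-1-(2,5-dimethoxyphenyl)-7-methyl-3-(tributylstannyl)octa-2,6-dien-4-yl 3-methylbutanoate | CC(C)=CC[C@@H](OC(=O)CC(C)C)/C(=C/Cc1cc(OC)ccc1OC)[Sn](CCCC)(CCCC)CCCC
F9 | step 7 | (2Z,4R)-1-(2,5-dimethoxyphenyl)-3-iodo-7-methylocta-2,6-dien-4-yl 3-methylbutanoate | CC(C)=CC[C@@H](OC(=O)CC(C)C)/C(I)=C/Cc1cc(OC)ccc1OC
F10 | step 5 | [3-(2,5-dimethoxyphenyl)prop-1-yn-1-yl]trimethylsilane | COc1ccc(OC)c(CC#C[Si](C)(C)C)c1
F11 | step 5 | 1,4-dimethoxy-2-(prop-2-yn-1-yl)benzene | COc1ccc(OC)c(CC#C)c1
F12 | step 5 | 1-(2,5-dimethoxyphenyl)-7-methyloct-6-en-2-yn-4-one | CC(C)=CCC(=O)C#CCc1cc(OC)ccc1OC
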